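**Retrosynthetic overview**
- The target is traced back to a cis-fused tricyclic lactone: the lactone carbonyl is the latent secondary methyl group and the ring oxygen is the phenol (lactol formation, then hydrazone reduction).
- Enabling feature: the phenolic oxygen is ortho to the quaternary ring carbon, and the secondary methyl on the neighbouring ring carbon is cis to the aryl group. The oxygen, two carbons of arene ring A, the quaternary carbon, the CH(CH3) carbon and that methyl carbon (as C=O) can therefore be closed to a δ-lactone, ring B, which is a coumarin whose C4=C3 bond is the future C(quaternary)–CH bond.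
- Key disconnection: both bonds from that C4=C3 unit to the three-carbon unit CH2–CH2–C(=CHBr). This is a (3+2) annulation of a 4-methylcoumarin-3-carboxylate with a 4-silylbut-3-ynyl zinc reagent: enantioselective conjugate addition, 5-exo-dig carbozincation by the zinc enolate, then bromination of the alkenylzinc.
- Ring order: ring A is bought; lactone ring B is closed first (acylation/Knoevenagel); cyclopentane ring C is closed in the key step; ring B is opened at the end, with the ester and silyl auxiliaries removed on the way.

Key step: step 3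

Assumption: the three building blocks (the bromo-hydroxyacetophenone, ethyl malonyl chloride and the silylated homopropargyl bromide) are taken as commercially available.

**Step 1**
Reactants: 1 1-(5-bromo-2-hydroxy-4-methylphenyl)ethan-1-one; 2 ethyl 3-chloro-3-oxopropanoate
Product: 4 ethyl 6-bromo-4,7-dimethyl-2-oxo-2H-chromene-3-carboxylate, via aryl ethyl malonate 3 (not isolated)
Conditions: pyridine, CH2Cl2, 0 °C to rt; then piperidine (cat.), AcOH (cat.), 40 °C
Reagents that add atoms: none
Why: O-Acylation of the phenol and amine-catalysed intramolecular Knoevenagel condensation of the malonate methylene with the ortho acetyl group should close lactone ring B as a 3-carboxycoumarin, a doubly activated acceptor; no stereocentre is formed.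

**Step 2**
Reactants: 5 (4-bromobut-1-yn-1-yl)trimethylsilane
Product: 7 [4-(trimethylsilyl)but-3-yn-1-yl][(trimethylsilyl)methyl]zinc, via Grignard reagent 6 (not isolated)
Conditions: Mg, Et2O, rt; then addition to Zn(OMe)2 (1.0 equiv) pretreated with Me3SiCH2MgCl (1.0 equiv), Et2O, 0 °C to rt; centrifugation (salt-free supernatant)
Reagents that add atoms: zinc dimethoxide, CO[Zn]OC; (trimethylsilyl)methylmagnesium chloride, C[Si](C)(C)C[Mg]Cl
Why: Grignard formation from the primary bromide and stepwise transmetalation on zinc dimethoxide (first the silylmethyl Grignard reagent, then 6), whose methoxymagnesium halide by-products precipitate, should give the salt-free mixed diorganozinc that asymmetric copper catalysis needs; the (trimethylsilyl)methyl group is a non-transferable ligand, so one equivalent of bromide 5 supplies the whole reagent, and the C-silyl group blocks the acetylenic C–H.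

**Step 3**
Reactants: 4 ethyl 6-bromo-4,7-dimethyl-2-oxo-2H-chromene-3-carboxylate; 7 [4-(trimethylsilyl)but-3-yn-1-yl][(trimethylsilyl)methyl]zinc (1.3 equiv)
Product: 10 ethyl (3Z,3aR,9bS)-8-bromo-3-[bromo(trimethylsilyl)methylidene]-7,9b-dimethyl-4-oxo-2,3,4,9b-tetrahydrocyclopenta[c]chromene-3a(1H)-carboxylate, via zinc enolate 8 (not isolated), via alkenylzinc 9 (not isolated)
Conditions: Cu(OTf)2 (5 mol%), BINOL-derived N,N-bis(1-phenylethyl)phosphoramidite (10 mol%; the unlike axis/amine diastereomer, of the handedness required for (4S)-8), toluene, −30 to 0 °C; then 50 °C; then NBS (3 equiv), THF, −40 to 0 °C; aq. NH4Cl work-up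
Reagents that add atoms: N-bromosuccinimide, O=C1CCC(=O)N1Br
Why: Proposed new method: the chiral catalyst formed from Cu(OTf)2 and the phosphoramidite should transfer the 4-silylbut-3-ynyl group of 7, and not the silylmethyl group, from zinc to C4 of the doubly activated coumarin (1,4-addition), the zinc enolate 8 should then add syn across the tethered silylalkyne to give the ester-chelated α-silyl alkenylzinc 9, and NBS should replace zinc by bromine with retention while the excess cleaves the remaining Zn–CH2SiMe3 bond. The closest known reaction types are the copper-catalysed enantioselective addition of dialkylzincs to 1-arylalkylidene malonate-type acceptors (benzylic quaternary centres), the selective alkyl transfer from alkyl[(trimethylsilyl)methyl]zincs in copper-mediated conjugate additions, and the intramolecular carbometalation of unactivated alkynes by metal enolates of active methine compounds followed by halogenolysis of the alkenyl–metal bond. Ring C closes in the 5-exo-dig mode, which puts the metal on the silicon-bearing carbon. The quaternary centre C9b is set by the ligand, which selects one face of the planar coumarin C3=C4 bond (one calibration run settles the choice of ligand enantiomer), and C3a needs no control because the tether on C9b can reach only the adjacent face of the enolate, which gives the cis ring fusion. The step needs 1,4- over 1,2-addition (secured by the soft copper alkyl and the alkylidene-malonate character of 4) and a syn, exo carbometalation (secured by the short tether, α-silyl stabilisation of the C–Zn bond and chelation by the ester), which places bromine cis to C3a as the target requires.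

**Step 4**
Reactants: 10 ethyl (3Z,3aR,9bS)-8-bromo-3-[bromo(trimethylsilyl)methylidene]-7,9b-dimethyl-4-oxo-2,3,4,9b-tetrahydrocyclopenta[c]chromene-3a(1H)-carboxylate
Product: 11 ethyl (3Z,3aR,9bS)-8-bromo-3-(bromomethylidene)-7,9b-dimethyl-4-oxo-2,3,4,9b-tetrahydrocyclopenta[c]chromene-3a(1H)-carboxylate
Conditions: Bu4NF (1.5 equiv), AcOH (1.5 equiv), THF, 0 °C to rt
Reagents that add atoms: none
Why: Fluoride-induced protodesilylation of a 1-bromo-1-silylalkene is a known reaction that proceeds with retention of alkene geometry, so hydrogen should take the place of silicon and bromine should stay cis to C3a; acetic acid buffers the medium and C3a carries no acidic hydrogen.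

**Step 5**
Reactants: 11 ethyl (3Z,3aR,9bS)-8-bromo-3-(bromomethylidene)-7,9b-dimethyl-4-oxo-2,3,4,9b-tetrahydrocyclopenta[c]chromene-3a(1H)-carboxylate
Product: 12 (3Z,3aR,9bR)-8-bromo-3-(bromomethylidene)-7,9b-dimethyl-2,3,3a,9b-tetrahydrocyclopenta[c]chromen-4(1H)-one
Conditions: LiCl (3 equiv), H2O (2 equiv), DMSO, 140 °C
Reagents that add atoms: none
Why: Krapcho dealkoxycarbonylation removes the activating ester, and α-protonation of the resulting lactone enolate should give the strongly favoured cis-fused 6-5 system, which fixes the C3a hydrogen cis to the C9b methyl group and keeps the exocyclic alkene.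

**Step 6**
Reactants: 12 (3Z,3aR,9bR)-8-bromo-3-(bromomethylidene)-7,9b-dimethyl-2,3,3a,9b-tetrahydrocyclopenta[c]chromen-4(1H)-one
Product: 13 (3Z,3aR,9bR)-8-bromo-3-(bromomethylidene)-7,9b-dimethyl-1,2,3,3a,4,9b-hexahydrocyclopenta[c]chromen-4-ol (both C4 epimers)
Conditions: i-Bu2AlH (1.2 equiv), CH2Cl2, −78 °C; aq. potassium sodium tartrate work-up
Reagents that add atoms: none
Why: Partial hydride reduction of the aryl lactone at low temperature should stop at the lactol (aluminium hemiacetal) and leave both C–Br bonds untouched.

**Step 7**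
Reactants: 13 (3Z,3aR,9bR)-8-bromo-3-(bromomethylidene)-7,9b-dimethyl-1,2,3,3a,4,9b-hexahydrocyclopenta[c]chromen-4-ol
Product: 15 4-bromo-2-[(1R,2R,3Z)-3-(bromomethylidene)-1,2-dimethylcyclopentyl]-5-methylphenol, via tosylhydrazone 14 (not isolated)
Conditions: TsNHNH2 (1.3 equiv), THF, rt; then catecholborane (4 equiv), CHCl3, 0 °C to rt; then NaOAc·3H2O, 60 °C
Reagents that add atoms: none
Why: The lactol opens to the hydroxy aldehyde, which is trapped as its tosylhydrazone and reduced by hydride transfer to C=N followed by loss of sulfinate and nitrogen (Caglioti-type hydrazone reduction), so the former lactone carbon should become the methyl group cis to the aryl ring and the phenol is set free under neutral, non-enolising conditions.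

**Compound list**
1 | 1-(5-bromo-2-hydroxy-4-methylphenyl)ethan-1-one | CC(=O)c1cc(Br)c(C)cc1O | starting material
2 | ethyl 3-chloro-3-oxopropanoate (ethyl malonyl chloride) | CCOC(=O)CC(Cl)=O | starting material
3 | 2-acetyl-4-bromo-5-methylphenyl ethyl propanedioate | CCOC(=O)CC(=O)Oc1cc(C)c(Br)cc1C(C)=O | intermediate
4 | ethyl 6-bromo-4,7-dimethyl-2-oxo-2H-chromene-3-carboxylate | CCOC(=O)C1=C(C)c2cc(Br)c(C)cc2OC1=O | intermediate
5 | (4-bromobut-1-yn-1-yl)trimethylsilane | C[Si](C)(C)C#CCCBr | starting material
6 | [4-(trimethylsilyl)but-3-yn-1-yl]magnesium bromide | C[Si](C)(C)C#CCC[Mg]Br | intermediate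
7 | [4-(trimethylsilyl)but-3-yn-1-yl][(trimethylsilyl)methyl]zinc | C[Si](C)(C)C#CCC[Zn]C[Si](C)(C)C | intermediate
8 | [(trimethylsilyl)methyl]zinc enolate (O-bound at C2) of ethyl (4S)-6-bromo-4,7-dimethyl-2-oxo-4-[4-(trimethylsilyl)but-3-yn-1-yl]chromane-3-carboxylate | CCOC(=O)C1=C(O[Zn]C[Si](C)(C)C)Oc2cc(C)c(Br)cc2[C@]1(C)CCC#C[Si](C)(C)C | intermediate
9 | alkenylzinc: compound 10 with [(trimethylsilyl)methyl]zinc in place of the vinylic bromine (zinc cis to C3a; 3Z,3aR,9bS) | Cc1cc(O3)c([C@]2(C)CC/C(=C(/[Zn]C[Si](C)(C)C)[Si](C)(C)C)[C@]2(C(=O)OCC)C3=O)cc1Br | intermediate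
10 | ethyl (3Z,3aR,9bS)-8-bromo-3-[bromo(trimethylsilyl)methylidene]-7,9b-dimethyl-4-oxo-2,3,4,9b-tetrahydrocyclopenta[c]chromene-3a(1H)-carboxylate | Cc1cc(O3)c([C@]2(C)CC/C(=C(/Br)[Si](C)(C)C)[C@]2(C(=O)OCC)C3=O)cc1Br | intermediate
11 | ethyl (3Z,3aR,9bS)-8-bromo-3-(bromomethylidene)-7,9b-dimethyl-4-oxo-2,3,4,9b-tetrahydrocyclopenta[c]chromene-3a(1H)-carboxylate | Cc1cc(O3)c([C@]2(C)CC/C(=C/Br)[C@]2(C(=O)OCC)C3=O)cc1Br | intermediate
12 | (3Z,3aR,9bR)-8-bromo-3-(bromomethylidene)-7,9b-dimethyl-2,3,3a,9b-tetrahydrocyclopenta[c]chromen-4(1H)-one | Cc1cc(O3)c([C@]2(C)CC/C(=C/Br)[C@@H]2C3=O)cc1Br | intermediate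
13 | (3Z,3aR,9bR)-8-bromo-3-(bromomethylidene)-7,9b-dimethyl-1,2,3,3a,4,9b-hexahydrocyclopenta[c]chromen-4-ol (both C4 epimers) | Cc1cc(O3)c([C@]2(C)CC/C(=C/Br)[C@@H]2C3O)cc1Br | intermediate
14 | N'-{[(1R,2R,5Z)-2-(5-bromo-2-hydroxy-4-methylphenyl)-5-(bromomethylidene)-2-methylcyclopentyl]methylidene}-4-methylbenzenesulfonohydrazide | Cc1cc(O)c([C@]2(C)CC/C(=C/Br)[C@@H]2C=NNS(=O)(=O)c3ccc(C)cc3)cc1Br | intermediate
15 | 4-bromo-2-[(1R,2R,3Z)-3-(bromomethylidene)-1,2-dimethylcyclopentyl]-5-methylphenol | Cc1cc(O)c([C@]2(C)CC/C(=C/Br)[C@@H]2C)cc1Br | target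

**Step count and risks**
Total step count: 7. Longest linear sequence: 6 steps (steps 1, 3, 4, 5, 6 and 7 from ketone 1; step 2 is the convergent branch).

Steps most likely to fail:

Step 3 (Proposed new method). The alkyl transfer to the hindered C4 may be slow or show poor facial selectivity, the silylmethyl group may compete in the transfer, and the zinc enolate may fail to carbometalate the silylalkyne, so that NBS brominates the enolate instead. The fallback uses known chemistry and sets out from 4 and Grignard reagent 6. CuI-catalysed conjugate addition (THF, −30 °C) gives the racemic adduct ethyl 6-bromo-4,7-dimethyl-2-oxo-4-[4-(trimethylsilyl)but-3-yn-1-yl]chromane-3-carboxylate F1. AgNO3 (cat.)/NBS in acetone converts the alkynylsilane into the bromoalkyne ethyl 6-bromo-4-(4-bromobut-3-yn-1-yl)-4,7-dimethyl-2-oxochromane-3-carboxylate F2. A gold-catalysed Conia-ene cyclisation (Ph3PAuCl/AgOTf, CH2Cl2) adds the 1,3-dicarbonyl C–H anti across the bromoalkyne, which should give the cis-fused (Z)-bromomethylidene lactone as the racemate, that is 11 together with its enantiomer ethyl (3Z,3aS,9bR)-8-bromo-3-(bromomethylidene)-7,9b-dimethyl-4-oxo-2,3,4,9b-tetrahydrocyclopenta[c]chromene-3a(1H)-carboxylate F3. Preparative chromatography on a chiral stationary phase separates the two, and the route is rejoined at 11.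

Step 7. The carbon α to the open-chain aldehyde is also allylic, so epimerisation or migration of the double bond into conjugation may occur during hydrazone formation, and the phenol may re-close to a chroman during reduction. The fallback sets out from lactone 12. LiBH4 (THF, 0 °C) reduces it directly to the diol 4-bromo-2-[(1R,2R,3Z)-3-(bromomethylidene)-2-(hydroxymethyl)-1-methylcyclopentyl]-5-methylphenol F4. TsCl/pyridine at 0 °C should sulfonylate the primary alcohol in preference to the hindered phenol and give [(1R,2R,5Z)-2-(5-bromo-2-hydroxy-4-methylphenyl)-5-(bromomethylidene)-2-methylcyclopentyl]methyl 4-methylbenzenesulfonate F5. LiEt3BH (THF, 0 °C) displaces the sulfonate by hydride, and the route is rejoined at 15.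

Step 4. The transient α-bromovinyl anion may undergo α-elimination (carbenoid pathways), or alkene geometry may erode during desilylation. The fallback sets out from 10 and is independent of the geometry delivered by step 3. NBS in MeCN (ipso-bromodesilylation) gives the gem-dibromoalkene ethyl (3aR,9bS)-8-bromo-3-(dibromomethylidene)-7,9b-dimethyl-4-oxo-2,3,4,9b-tetrahydrocyclopenta[c]chromene-3a(1H)-carboxylate F6. Pd(PPh3)4 (cat.)/Bu3SnH at rt should remove selectively the less hindered vinylic bromine, the one trans to the quaternary C3a, because the activated dibromoalkene reacts with zerovalent palladium much faster than the aryl bromide. This leaves bromine cis to C3a, and the route is rejoined at 11.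

**Further compounds**
F1 | step 3 | ethyl 6-bromo-4,7-dimethyl-2-oxo-4-[4-(trimethylsilyl)but-3-yn-1-yl]chromane-3-carboxylate (racemic, both C3 epimers) | CCOC(=O)C1C(=O)Oc2cc(C)c(Br)cc2C1(C)CCC#C[Si](C)(C)C
F2 | step 3 | ethyl 6-bromo-4-(4-bromobut-3-yn-1-yl)-4,7-dimethyl-2-oxochromane-3-carboxylate (racemic) | CCOC(=O)C1C(=O)Oc2cc(C)c(Br)cc2C1(C)CCC#CBr
F3 | step 3 | ethyl (3Z,3aS,9bR)-8-bromo-3-(bromomethylidene)-7,9b-dimethyl-4-oxo-2,3,4,9b-tetrahydrocyclopenta[c]chromene-3a(1H)-carboxylate (enantiomer of 11) | Cc1cc(O3)c([C@@]2(C)CC/C(=C/Br)[C@@]2(C(=O)OCC)C3=O)cc1Br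
F4 | step 7 | 4-bromo-2-[(1R,2R,3Z)-3-(bromomethylidene)-2-(hydroxymethyl)-1-methylcyclopentyl]-5-methylphenol | Cc1cc(O)c([C@]2(C)CC/C(=C/Br)[C@@H]2CO)cc1Br
F5 | step 7 | [(1R,2R,5Z)-2-(5-bromo-2-hydroxy-4-methylphenyl)-5-(bromomethylidene)-2-methylcyclopentyl]methyl 4-methylbenzenesulfonate | Cc1cc(O)c([C@]2(C)CC/C(=C/Br)[C@@H]2COS(=O)(=O)c3ccc(C)cc3)cc1Br
F6 | step 4 | ethyl (3aR,9bS)-8-bromo-3-(dibromomethylidene)-7,9b-dimethyl-4-oxo-2,3,4,9b-tetrahydrocyclopenta[c]chromene-3a(1H)-carboxylate | Cc1cc(O3)c([C@]2(C)CCC(=C(Br)Br)[C@]2(C(=O)OCC)C3=O)cc1Br
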